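At late times, once J and the chain behind it have emptied, a mole of J charged stands as E or as Z, with L booked as E. Close that ledger first and leave the rates for later.

| flask | J | D | temperature | remark | time |
|---|---|---|---|---|---|
| delta | 0.055 M | 0.11 M | −12 °C | run made earlier |  |
| epsilon | 0.22 M | 0.11 M | 37 °C | run made earlier |  |
| teal | 0.11 M | 0.110 M | 25 °C |  | 8.0 d |
| ochre | 0.11 M | 0.110 M | 55 °C |  | 8.0 d |
| blue | 0.11 M | 0.110 M | −5 °C |  | 8.0 d |
| green | 0.11 M | 0.110 M | −35 °C |  | 8.0 d |

| run | time / d | E / % | J / % |
|---|---|---|---|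
| delta | 10.0 | 1 | 96 |
| delta | 20.0 | 0 | 97 |
| delta | 30.0 | 0 | 96 |
| delta | 40.0 | 0 | 94 |
| delta | 50.0 | 0 | 90 |
| delta | 60.0 | 0 | 90 |
| epsilon | 0.500 | 2 | 38 |
| epsilon | 0.625 | 0 | 27 |
| epsilon | 1.04 | 12 | 12 |
| epsilon | 2.00 | 36 | 1 |
| epsilon | 3.00 | 53 | 2 |
| epsilon | 6.00 | 65 | 0 |

(scatter of a reading: 1.5 percentage points)

- a species is counted by the J in it: one L counts as two
- amounts and yields of E count L too
- steps that have been proposed: J -> Q; Q -> G; G -> X; X -> E; Q + D -> Z; J + E <-> L
- in an amount of E, one L counts as one E

* the best flask by amount of E, in percent of the J charged; "all alike" if 1.5 percentage points covers them all (teal / ochre / blue / green / all alike)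
* amount of E at the end, in percent of the J charged, teal
* amount of E at the end, in percent of the J charged, ochre
* amount of E at the end, in percent of the J charged, blue
* amount of E at the end, in percent of the J charged, green

Take the proposed steps. J gives Q, and Q has two exits: into G, at a rate that goes with cQ, or with D to Z, at a rate that goes with cQ·cD. Divide the second rate by the first. Both cQ and time drop out, leaving dcZ/dn = κ·cD, where n is the concentration that has passed from Q into G. Each Z costs one D, so the integrated rule is ln(charged cD / final cD) = κ·n, and once G and X have emptied, n is cE.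

Now book the epsilon run at 6.00 d. J, the limiting reagent, reads 0% and E reads 65%. Taking the chain as emptied, the rest is Z, so cE = 0.143 M and cZ = 0.0770 M. That leaves cD = 0.0330 M of the 0.11 M charged. The rule then reads 8.42 M⁻¹, with the scatter of the readings in it. This κ is the trap ratio: the rate of Q + D → Z per unit of cD, divided by the rate of Q → G, which is the selectivity factor between the two exits.

Apply it to ochre. With equal charges, the ledger makes final cD equal to final cE, so the share f of J booked as E obeys ln(1/f) = κ·cJ·f. One Newton step from 0.5 gives 57.9%. That is my own reckoning, and it carries κ unchanged from 37 °C to 55 °C, which no earlier run tests. It is an estimate for a finished flask and gives no time.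

The forecast names ochre, saying “Ochre should reach that ceiling”. It gives teal 24% (11% to 42%), ochre 62% (52% to 73%), blue 0% (0% to 1%) and green 0% (0% to 0.5%). Its ochre figure stands above mine.

The simulation gives ochre as best: teal 24.1%, ochre 67.9%, blue 0%, green 0%.

    J → Q (k = 0.0190 h⁻¹, Ea = 95.0 kJ mol⁻¹)
    Q → G (k = 0.00750 h⁻¹, Ea = 106 kJ mol⁻¹)
    G → X (k = 0.0110 h⁻¹, Ea = 111 kJ mol⁻¹)
    X → E (k = 0.230 h⁻¹, Ea = 104 kJ mol⁻¹)
    Q + D → Z (k = 0.0940 M⁻¹ h⁻¹, Ea = 82.0 kJ mol⁻¹)
    J + E ⇌ L, settled at all times (K = 10.0 M⁻¹, ΔH = 4.00 kJ mol⁻¹)
    (constants at 25 °C)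

Ochre's shortfall from full yield is the step Q + D → Z, which books 32.1% of the J as Z: ochre holds 67.9% E with that step and 100% without it, and its E stands 5.9 percentage points above the forecast. Put ochre's ledger through the rule: its trap ratio is 5.17 M⁻¹, less than the 8.42 M⁻¹ read at 37 °C. Carry that value to the neighbour of ochre charged with 0.44 M of D, which ends with 32.5% E. The rule gives 83.1% of its D left, and that flask holds 83.1%.

The earlier runs and the new flask are simulated from invented constants; noise was put on by code.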